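## Structural features

CNP0325605.1 is built from two bicyclic halves. In each, a cyclohexane (C6–C11) is trans-fused along C6–C7 to a 2,2-dimethyloxepan-3-one (O1, C2–C7), and the halves are joined by the C12–C12′ ethylene bridge between the ring carbons C11 and C11′. Around each cyclohexane stand four contiguous stereocentres: the quaternary C6 (axial methyl), the ether carbon C7 (equatorial oxygen), the ring CH C11 (axial hydrogen, equatorial bridge) and the tertiary acetoxy carbon C10. C6, C7 and C11 are S in both halves, but C10 is R in one half (acetate axial, 1,3-syn to the C6 methyl) and S in the other (acetate equatorial, methyl axial), so the molecule has no C2 axis. The fragile groups are the two tertiary acetates (ionisation, elimination, acyl transfer to carbanions) and the two ketones, enolisable at C4 and flanked by a fully substituted ether carbon. The real difficulties are the seven-membered ether with a quaternary carbon on oxygen next to a ketone, the opposite C10 configurations, and C11, which lies between two fully substituted carbons and must carry the bridge. The key step uses the O1–C2(Me2)–C3(=O)–C4 array of the oxepanone: without C3 the ring is a six-membered enol ether C2=C4 that derives from a δ-lactone fused at C6–C7, and the inserted carbon arrives as a vinyl bromide, a masked ketone.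

## Logic of the disconnections

42 ⇒ 41 ⇒ 40. The acetyl C–O bonds at C10 and C10′ are cut, then the O–Si bonds. Tertiary acetates survive neither carbanions nor organolithiums, so they go on last and all earlier compounds carry silyl ethers. The forward steps must acylate two hindered tertiary alcohols without ionising them or touching the ketones.

40 ⇒ 39 ⇒ 36. The C12–C12′ single bond is traced to a double bond, and both C3 carbonyls to C3–Br bonds. With the ketones still masked in 36, no enolisable carbonyl is present when the bridge is made, and the bromine-to-oxygen exchange is done once for both halves. The forward steps must achieve twofold bromine–lithium exchange without opening the ether rings and must hydrogenate only C12=C12′.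

36 ⇒ 22 + 35. The C12=C12′ bond is cut. This divides the molecule into halves that differ only at C10 and in the oxidation level of C12, so that each C10 configuration is made separately. The olefination must tolerate two very hindered partners; its geometry is irrelevant.

22 ⇒ 21 and 35 ⇒ 34 ⇒ 33 ⇒ 32. Only C12–O, C12–S and S–O bonds change. 21 and 32 are the same bis(silyl ether) in the two C10 series, so one protecting-group pattern serves both halves. The primary silyl ether must be differentiated from the tertiary one.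

21 ⇒ 20 and 32 ⇒ 31. One C2–CH3 bond is cut, returning the gem-dimethyl ether carbon to a mixed ketal. Methyl must be delivered to C2 and not to C4 of the allyl cation.

20 ⇒ 17 and 31 ⇒ 29. This is the key disconnection: C3 is removed by cutting C2–C3 and C3–C4, and the C2–C4 bond is restored. The seven-membered bromo ketal becomes a six-membered enol ether with no new stereochemical problem. The forward step needs a carbene that adds only to the enol ether and a clean ionisation of the adduct.

17 ⇒ 14 and 29 ⇒ 27. The C2–CH3 bond is cut back to the C2 carbonyl of a δ-lactone. The enol ether double bond is then placed unambiguously by the lactone enolate. The forward step must couple a hydrolytically labile ketene acetal phosphate.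

14 ⇒ 13 ⇒ 11 ⇒ 10 and 27 ⇒ 26 ⇒ 24 ⇒ 23 ⇒ 10. The O–Si bonds are cut, then the lactone bond O1–C2. At C10, the C10–CH3 bond is cut in the R series (11 ⇐ 10) and the C10–O bond in the S series (24 ⇐ 23 ⇐ 10). Both halves converge on the single ketone 10. The two forward sequences must attack C10 from the same, less hindered face, once with carbon and once with oxygen.

10 ⇒ 9 ⇒ 6 + 7. The C11–C12 bond and the C5–C6 bond are cut. This removes the quaternary centre and reduces the problem to an enone with one stereocentre and a three-carbon homoenolate. The conjugate addition must go anti to the C7 oxygen, and C12 must enter C11 cis to the C6 methyl.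

6 ⇒ 5 ⇒ 4 ⇒ 2 ⇒ 1. The O–Si bond, the C3–CH3 bond of the enone (carbonyl transposition) and the C–O bond at the future C7 are cut. This leads to a commercial vinylogous ester. The single stereocentre must be obtained enantiopure, here by resolution.

## Other disconnections considered

Alternative 1: The cut runs through C6–C7 and C10–C11 of both cyclohexanes at once. The carbocyclic core falls apart into two molecules of the bis(silyloxy)diene A3 and the dienedial A2, whose central CH2–CH2 unit already is the C12–C12′ bridge. In the forward sense a chiral oxazaborolidinium triflimide activates each formyl group of A2, and two Diels–Alder additions of A3 would give the C2-symmetric bis(cyclohexenecarbaldehyde) A1.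
- In its favour: eight stereocentres and two rings come from achiral acyclic materials in one catalytic operation. C6, C7 and C11 are related by suprafacial, formyl-exo addition to an E-enal, and the bridge never has to be forged between two congested C11 centres.
- Where it is better than the chosen plan: on C11 control, on the union, and on absolute control (catalyst instead of a resolution).
- Against it here: α,β-disubstituted enals are reluctant dienophiles, and the second cycloaddition must repeat the catalyst's sense or a meso isomer accompanies A1. The formyl carbon is only C5, so C4, C3, C2 and the whole seven-membered ether remain to be built at both ends. The C7 and C10 silyl ethers in each ring are alike. Most seriously, A1 is C2-symmetric and the target is not, so two homotopic C10 oxygens would have to end as carbinols of opposite configuration.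
- Comparison: both plans rest on concerted, well-understood key events. The chosen plan answers the oxepanone and the C10 difference directly. In step economy the alternative leads up to the carbocycles and should lose that lead between A1 and two different oxepanone halves.

Alternative 2: The cut is at O1–C2 and C6–C11 of both halves, which unravels all four rings to the tetraepoxide bis(allylsilane) A5. In the forward sense Me3SiOTf, buffered by 2,6-di-tert-butyl-4-methylpyridine, would activate each terminal epoxide. The neighbouring epoxide oxygen attacks the tertiary C2 (oxepane), and C11 of the allylsilane opens the resulting epoxonium ion at C6 (cyclohexane), giving the bis(exocyclic methylene) diol A4.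
- In its favour: four rings and the C6, C7 and C11 centres of both halves form in one step, with configuration set by catalyst-controlled epoxidation of E-alkenes. C3 arrives already oxygenated, so one oxidation replaces the lactone, carbene, methylation and borylation sequence.
- Where it is equal or better: in ring-forming step economy it is clearly the better plan. In using strain release to drive formation of the seven-membered ring it is the equal of the chosen plan.
- Against it here: four consecutive ring closures must each choose the endo mode at C2 and the carbon nucleophile at C6, and partial cyclisation and elimination pathways multiply over two ends. The substrate needs four of six trisubstituted alkenes epoxidised while two allylsilanes stay intact. A4 is again C2-symmetric, so its two identical methylene groups would have to be hydrated with opposite sense.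
- Comparison: the chosen plan is better on the C10 problem, because the two epimers are made in separate fragments by reactions of defined facial sense, and it is more predictable step by step. The alternative is shorter if the cascade and the desymmetrisation could be made to work.

Alternative 3: The cut is the C6–methyl bond, seen as the methylene of a cyclopropane spanning C6 and C11. In the forward sense Et2Zn and CH2I2 cyclopropanate the C6=C11 bond of the cyclohexenol A7 from the face of its C7 hydroxyl to give A6. Oxidation at C10 and reductive cleavage of the C11–CH2 bond would then reveal the angular methyl and a regiodefined C10/C11 enolate. The oxepane would come from epoxidation of the side-chain alkene and endo opening by the C7 oxygen.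
- In its favour: zinc-alkoxide-directed methylene transfer is one of the most dependable ways to place carbon cis to a hydroxyl on a cyclohexene. C3 is obtained at the alcohol level without a ring enlargement.
- Where it is equal or better: the C6/C7 relationship is fixed at least as securely as by the anti conjugate addition of the chosen plan.
- Against it here: closure of the seven-membered ring by epoxide opening competes with the six-membered exo mode, whereas in the chosen plan the ring size is dictated by which bond of the cyclopropane breaks. The route needs more redox and protecting-group steps per half (C10 ether, oxidation, dissolving-metal cleavage beside an alkene or epoxide). C12 still has to be introduced at C11 by enolate trapping, with the same facial question as in the chosen plan (equal on that point). C10 must still be elaborated twice.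
- Comparison: the alternative is at least as sound for the quaternary centre, less secure for the oxepane, and longer.

Key step: step 11

Remark on the chemistry (assumption): the lipase in step 3 is taken to follow the usual size rule for secondary carbinols (faster acylation of the R alcohol), and the E/Z composition of 36 is immaterial because both isomers give 40.

Step 1
Reactants: 1 3-ethoxycyclohex-2-en-1-one
Product: 2 rac-3-ethoxy-6-hydroxycyclohex-2-en-1-one
Conditions: KN(SiMe3)2, THF, –78 °C; 2-(phenylsulfonyl)-3-phenyloxaziridine; NH4Cl (aq)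
Reagents that add atoms: 2-(phenylsulfonyl)-3-phenyloxaziridine O=S(=O)(c1ccccc1)N1OC1c1ccccc1
Why: Kinetic deprotonation of the vinylogous ester occurs at C6 (α′), and the potassium enolate takes up electrophilic oxygen from the N-sulfonyloxaziridine (enolate hydroxylation); the product is racemic.

Step 2
Reactants: 2 rac-3-ethoxy-6-hydroxycyclohex-2-en-1-one
Product: 4 rac-4-hydroxy-3-methylcyclohex-2-en-1-one, via carbinol adduct 3 (not isolated)
Conditions: MeLi (2.5 equiv), THF, –78 → 0 °C; then 1 M HCl, 0 °C → rt
Reagents that add atoms: methyllithium [Li]C; water O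
Why: Stork–Danheiser transposition: after deprotonation of the hydroxyl, MeLi adds 1,2 to the vinylogous ester carbonyl, and acid hydrolysis of the enol ether with loss of water from the tertiary carbinol gives the 3-methyl enone with the hydroxylated carbon now at C4.

Step 3
Reactants: 4 rac-4-hydroxy-3-methylcyclohex-2-en-1-one
Product: 5 (S)-4-hydroxy-3-methylcyclohex-2-en-1-one
Conditions: lipase PS (Burkholderia cepacia, immobilised), vinyl acetate, t-BuOMe, 30 °C, stopped a little past half conversion; chromatography
Reagents that add atoms: none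
Why: Lipase-catalysed kinetic resolution by irreversible transesterification; the methyl-bearing sp2 carbon is the large substituent, so the R alcohol should be acetylated faster and the S alcohol should remain.

Step 4
Reactants: 5 (S)-4-hydroxy-3-methylcyclohex-2-en-1-one
Product: 6 (S)-4-[(tert-butyldimethylsilyl)oxy]-3-methylcyclohex-2-en-1-one
Conditions: t-BuMe2SiCl, imidazole, DMF, rt
Reagents that add atoms: tert-butyldimethylsilyl chloride CC(C)(C)[Si](C)(C)Cl
Why: Standard silylation of a secondary alcohol; the bulky silyl ether later directs the conjugate addition to the opposite face.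

Step 5
Reactants: 6 (S)-4-[(tert-butyldimethylsilyl)oxy]-3-methylcyclohex-2-en-1-one; 7 [(1-ethoxycyclopropyl)oxy]trimethylsilane
Product: 9 ethyl 3-[(1S,6S)-6-(tert-butyldimethylsilyloxy)-1-methyl-3-(trimethylsilyloxy)cyclohex-2-en-1-yl]propanoate, via zinc homoenolate 8 (not isolated)
Conditions: 7, ZnCl2, Et2O, rt; then 6, CuBr·SMe2 (cat.), HMPA, THF, 0 °C → rt; Et3N, pentane work-up
Reagents that add atoms: [(1-ethoxycyclopropyl)oxy]trimethylsilane (7) CCOC1(O[Si](C)(C)C)CC1
Why: ZnCl2 opens the siloxycyclopropane to Zn(CH2CH2CO2Et)2 and Me3SiCl; copper-catalysed, Me3SiCl-accelerated conjugate addition to the β,β-disubstituted enone then occurs anti to the adjacent C7 silyloxy group, setting the quaternary C6 (propanoate trans, methyl cis to OSi), and the enolate is held as its trimethylsilyl ether.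

Step 6
Reactants: 9 ethyl 3-[(1S,6S)-6-(tert-butyldimethylsilyloxy)-1-methyl-3-(trimethylsilyloxy)cyclohex-2-en-1-yl]propanoate
Product: 10 ethyl 3-[(1S,2R,6S)-6-(tert-butyldimethylsilyloxy)-2-(hydroxymethyl)-1-methyl-3-oxocyclohexyl]propanoate
Conditions: HCHO (37% aq.), Yb(OTf)3 (10 mol %), THF, rt
Reagents that add atoms: formaldehyde C=O
Why: Lanthanide-triflate-catalysed aqueous Mukaiyama aldol addition at the regiodefined enol ether carbon C11; formaldehyde should enter anti to the larger C6 substituent (the propanoate chain), cis to the C6 methyl, which also puts CH2OH equatorial in the chair whose only axial group is that methyl.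

Step 7
Reactants: 10 ethyl 3-[(1S,2R,6S)-6-(tert-butyldimethylsilyloxy)-2-(hydroxymethyl)-1-methyl-3-oxocyclohexyl]propanoate
Product: 11 ethyl 3-[(1S,2R,3R,6S)-6-(tert-butyldimethylsilyloxy)-3-hydroxy-2-(hydroxymethyl)-1,3-dimethylcyclohexyl]propanoate
Conditions: MeMgBr (3 equiv), CeCl3, THF, –78 °C; NH4Cl (aq)
Reagents that add atoms: methylmagnesium bromide C[Mg]Br
Why: Organocerium 1,2-addition to the ketone, chemoselective over the ester at low temperature; axial approach to C10 is blocked by the syn-axial C6 methyl, so methyl enters equatorially and the new hydroxyl is axial (10R).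

Step 8
Reactants: 11 ethyl 3-[(1S,2R,3R,6S)-6-(tert-butyldimethylsilyloxy)-3-hydroxy-2-(hydroxymethyl)-1,3-dimethylcyclohexyl]propanoate
Product: 13 (4aS,5R,6R,8aS)-6-hydroxy-5-(hydroxymethyl)-4a,6-dimethyloctahydro-2H-chromen-2-one, via triol ester 12 (not isolated)
Conditions: Bu4NF, THF, 0 → 40 °C; NH4Cl (aq)
Reagents that add atoms: none
Why: Fluoride desilylation frees the C7 alkoxide, which is trans-diequatorial to the propanoate chain and closes the trans-fused δ-lactone by acyl substitution; the six-membered lactone is favoured over the seven-membered one available to the C12 hydroxyl, and no stereocentre is touched.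

Step 9
Reactants: 13 (4aS,5R,6R,8aS)-6-hydroxy-5-(hydroxymethyl)-4a,6-dimethyloctahydro-2H-chromen-2-one
Product: 14 (4aS,5R,6R,8aS)-4a,6-dimethyl-6-(triethylsilyloxy)-5-[(triethylsilyloxy)methyl]octahydro-2H-chromen-2-one
Conditions: Et3SiOTf (3 equiv), 2,6-lutidine, CH2Cl2, –78 → 0 °C
Reagents that add atoms: triethylsilyl trifluoromethanesulfonate CC[Si](CC)(CC)OS(=O)(=O)C(F)(F)F
Why: Silyl triflate silylation covers the primary and the hindered tertiary hydroxyl in one operation; silyl ethers avoid a benzylic ether C–H that could suffer carbene insertion or metalation later.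

Step 10
Reactants: 14 (4aS,5R,6R,8aS)-4a,6-dimethyl-6-(triethylsilyloxy)-5-[(triethylsilyloxy)methyl]octahydro-2H-chromen-2-one; 15 trimethylaluminium
Product: 17 (4aS,5R,6R,8aS)-2,4a,6-trimethyl-6-(triethylsilyloxy)-5-[(triethylsilyloxy)methyl]-4a,5,6,7,8,8a-hexahydro-4H-chromene, via ketene acetal phosphate 16 (not isolated)
Conditions: KN(SiMe3)2, (PhO)2P(O)Cl, THF, –78 °C; then Pd(PPh3)4 (5 mol %), Me3Al, –78 °C → rt
Reagents that add atoms: trimethylaluminium (15) C[Al](C)C
Why: O-phosphorylation of the lactone enolate gives the ketene acetal phosphate, which undergoes cross-coupling with Me3Al under zerovalent palladium catalysis (oxidative addition into C–OP, transmetalation, reductive elimination); the C2=C4 position of the double bond is fixed by the lactone enolate, and the labile phosphate is used without isolation.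

Step 11
Reactants: 17 (4aS,5R,6R,8aS)-2,4a,6-trimethyl-6-(triethylsilyloxy)-5-[(triethylsilyloxy)methyl]-4a,5,6,7,8,8a-hexahydro-4H-chromene; 18 bromoform
Product: 20 (5aS,6R,7R,9aS)-3-bromo-2-methoxy-2,5a,7-trimethyl-7-(triethylsilyloxy)-6-[(triethylsilyloxy)methyl]-2,5,5a,6,7,8,9,9a-octahydro-1-benzoxepine (C2 epimers), via dibromocyclopropane 19 (not isolated)
Conditions: CHBr3, KOtBu, pentane, –20 → 0 °C; filter, concentrate; then AgOAc, NaHCO3, MeOH, 45 °C, dark
Reagents that add atoms: bromoform (18) BrC(Br)Br; methanol CO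
Why: tert-Butoxide deprotonates bromoform and loss of bromide gives singlet dibromocarbene, which adds in a concerted cheletropic [2+1] step to the C2=C4 enol ether of 17, the only π bond, to give the 7,7-dibromo-2-oxabicyclo[4.1.0]heptane 19 (new bonds C2–C3 and C3–C4). Silver ion then removes the endo bromide while the shared C2–C4 bond opens in a disrotatory two-electron electrocyclic process (Woodward–Hoffmann–DePuy rule), the ring oxygen stabilising the allyl cation as an oxocarbenium ion at C2. Methanol captures the ion at C2, the site of highest positive charge, and the exo bromine stays on C3 as a vinyl bromide. The closest known reaction type is the dihalocarbene cyclopropanation of glycals followed by silver- or base-assisted enlargement of the adducts to 2-alkoxy-3-halo-oxepines. The seven-membered ring is not closed by a cyclisation: it arises by ring enlargement when the zero-atom bridge of the bicycle is cleaved, the six-membered ring growing by the carbene carbon. No lasting stereocentre is made, since either face of carbene addition leaves an endo bromine able to ionise, both C2 epimers of 20 converge in step 12, and C6, C7, C10 and C11 are spectators. The step needs chemoselectivity for the enol ether (both hydroxyls are silyl ethers, so no benzylic or allylic ether C–H or second π system competes), capture at C2 rather than C4 (secured by the ring oxygen) and survival of the silyl ethers (secured by the NaHCO3 buffer).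

Step 12
Reactants: 20 (5aS,6R,7R,9aS)-3-bromo-2-methoxy-2,5a,7-trimethyl-7-(triethylsilyloxy)-6-[(triethylsilyloxy)methyl]-2,5,5a,6,7,8,9,9a-octahydro-1-benzoxepine; 15 trimethylaluminium
Product: 21 (5aS,6R,7R,9aS)-3-bromo-2,2,5a,7-tetramethyl-7-(triethylsilyloxy)-6-[(triethylsilyloxy)methyl]-2,5,5a,6,7,8,9,9a-octahydro-1-benzoxepine
Conditions: Me3Al (3 equiv), CH2Cl2, –78 → 0 °C
Reagents that add atoms: trimethylaluminium (15) C[Al](C)C
Why: Me3Al ionises the allylic mixed ketal to the oxocarbenium ion and transfers methyl to C2 (Lewis-acid-mediated C-alkylation of a ketal); both ketal epimers converge on the gem-dimethyl ether, and attack at C2 rather than C4 keeps the C3=C4 vinyl bromide.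

Step 13
Reactants: 21 (5aS,6R,7R,9aS)-3-bromo-2,2,5a,7-tetramethyl-7-(triethylsilyloxy)-6-[(triethylsilyloxy)methyl]-2,5,5a,6,7,8,9,9a-octahydro-1-benzoxepine
Product: 22 (5aS,6S,7R,9aS)-3-bromo-2,2,5a,7-tetramethyl-7-(triethylsilyloxy)-2,5,5a,6,7,8,9,9a-octahydro-1-benzoxepine-6-carbaldehyde
Conditions: (COCl)2, DMSO, CH2Cl2, –78 → –40 °C; Et3N, –78 → 0 °C
Reagents that add atoms: none
Why: Swern oxidation applied directly to the primary triethylsilyl ether, which is displaced at silicon by the chlorosulfonium species and oxidised, while the tertiary silyl ether is inert; C11 keeps its configuration under the cold, briefly basic conditions.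

Step 14
Reactants: 10 ethyl 3-[(1S,2R,6S)-6-(tert-butyldimethylsilyloxy)-2-(hydroxymethyl)-1-methyl-3-oxocyclohexyl]propanoate
Product: 23 ethyl 3-[(1S,2R,6S)-6-(tert-butyldimethylsilyloxy)-2-(hydroxymethyl)-1-methyl-3-methylidenecyclohexyl]propanoate
Conditions: Zn, CH2Br2, TiCl4, THF/CH2Cl2, 0 °C → rt
Reagents that add atoms: dibromomethane BrCBr
Why: Takai–Lombardo methylenation; the non-basic geminal dimetallic reagent methylenates the hindered β-hydroxy ketone without retro-aldol cleavage or epimerisation at C11 and leaves the ester alone.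

Step 15
Reactants: 23 ethyl 3-[(1S,2R,6S)-6-(tert-butyldimethylsilyloxy)-2-(hydroxymethyl)-1-methyl-3-methylidenecyclohexyl]propanoate
Product: 24 ethyl 3-[(1S,2R,3S,6S)-6-(tert-butyldimethylsilyloxy)-3-hydroxy-2-(hydroxymethyl)-1,3-dimethylcyclohexyl]propanoate
Conditions: Co(acac)2 (cat.), PhSiH3, O2 (1 atm), THF, rt; Na2S2O3 (aq)
Reagents that add atoms: dioxygen O=O
Why: Mukaiyama hydration: hydrogen-atom transfer from a cobalt hydride gives the tertiary C10 radical (Markovnikov), which should be captured by O2 on the equatorial face, away from the syn-axial C6 methyl, so that after reduction the hydroxyl is equatorial and the new methyl axial (10S).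

Step 16
Reactants: 24 ethyl 3-[(1S,2R,3S,6S)-6-(tert-butyldimethylsilyloxy)-3-hydroxy-2-(hydroxymethyl)-1,3-dimethylcyclohexyl]propanoate
Product: 26 (4aS,5R,6S,8aS)-6-hydroxy-5-(hydroxymethyl)-4a,6-dimethyloctahydro-2H-chromen-2-one, via triol ester 25 (not isolated)
Conditions: Bu4NF, THF, 0 → 40 °C; NH4Cl (aq)
Reagents that add atoms: none
Why: As in step 8: desilylation at C7 and alkoxide-driven closure of the trans-fused δ-lactone.

Step 17
Reactants: 26 (4aS,5R,6S,8aS)-6-hydroxy-5-(hydroxymethyl)-4a,6-dimethyloctahydro-2H-chromen-2-one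
Product: 27 (4aS,5R,6S,8aS)-4a,6-dimethyl-6-(triethylsilyloxy)-5-[(triethylsilyloxy)methyl]octahydro-2H-chromen-2-one
Conditions: Et3SiOTf (3 equiv), 2,6-lutidine, CH2Cl2, –78 → 0 °C
Reagents that add atoms: triethylsilyl trifluoromethanesulfonate CC[Si](CC)(CC)OS(=O)(=O)C(F)(F)F
Why: As in step 9: one-step silylation of the primary and the tertiary hydroxyl.

Step 18
Reactants: 27 (4aS,5R,6S,8aS)-4a,6-dimethyl-6-(triethylsilyloxy)-5-[(triethylsilyloxy)methyl]octahydro-2H-chromen-2-one; 15 trimethylaluminium
Product: 29 (4aS,5R,6S,8aS)-2,4a,6-trimethyl-6-(triethylsilyloxy)-5-[(triethylsilyloxy)methyl]-4a,5,6,7,8,8a-hexahydro-4H-chromene, via ketene acetal phosphate 28 (not isolated)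
Conditions: KN(SiMe3)2, (PhO)2P(O)Cl, THF, –78 °C; then Pd(PPh3)4 (5 mol %), Me3Al, –78 °C → rt
Reagents that add atoms: trimethylaluminium (15) C[Al](C)C
Why: As in step 10: enol phosphate formation and palladium-catalysed methyl cross-coupling to the C2=C4 enol ether.

Step 19
Reactants: 29 (4aS,5R,6S,8aS)-2,4a,6-trimethyl-6-(triethylsilyloxy)-5-[(triethylsilyloxy)methyl]-4a,5,6,7,8,8a-hexahydro-4H-chromene; 18 bromoform
Product: 31 (5aS,6R,7S,9aS)-3-bromo-2-methoxy-2,5a,7-trimethyl-7-(triethylsilyloxy)-6-[(triethylsilyloxy)methyl]-2,5,5a,6,7,8,9,9a-octahydro-1-benzoxepine (C2 epimers), via dibromocyclopropane 30 (not isolated)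
Conditions: CHBr3, KOtBu, pentane, –20 → 0 °C; filter, concentrate; then AgOAc, NaHCO3, MeOH, 45 °C, dark
Reagents that add atoms: bromoform (18) BrC(Br)Br; methanol CO
Why: The key ring enlargement of step 11 repeated on the C10 epimer: dibromocarbene [2+1] addition to C2=C4, silver-assisted disrotatory opening of the shared bond and capture of the oxocarbenium ion by methanol at C2; the remote C10 centre does not take part.

Step 20
Reactants: 31 (5aS,6R,7S,9aS)-3-bromo-2-methoxy-2,5a,7-trimethyl-7-(triethylsilyloxy)-6-[(triethylsilyloxy)methyl]-2,5,5a,6,7,8,9,9a-octahydro-1-benzoxepine; 15 trimethylaluminium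
Product: 32 (5aS,6R,7S,9aS)-3-bromo-2,2,5a,7-tetramethyl-7-(triethylsilyloxy)-6-[(triethylsilyloxy)methyl]-2,5,5a,6,7,8,9,9a-octahydro-1-benzoxepine
Conditions: Me3Al (3 equiv), CH2Cl2, –78 → 0 °C
Reagents that add atoms: trimethylaluminium (15) C[Al](C)C
Why: As in step 12: methyl transfer from aluminium to the oxocarbenium carbon C2.

Step 21
Reactants: 32 (5aS,6R,7S,9aS)-3-bromo-2,2,5a,7-tetramethyl-7-(triethylsilyloxy)-6-[(triethylsilyloxy)methyl]-2,5,5a,6,7,8,9,9a-octahydro-1-benzoxepine
Product: 33 [(5aS,6R,7S,9aS)-3-bromo-2,2,5a,7-tetramethyl-7-(triethylsilyloxy)-2,5,5a,6,7,8,9,9a-octahydro-1-benzoxepin-6-yl]methanol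
Conditions: PPTS (cat.), MeOH/CH2Cl2, 0 °C
Reagents that add atoms: none
Why: Mild acid methanolysis removes the unhindered primary triethylsilyl ether much faster than the tertiary one; the allylic ether at C2 is not ionised under these conditions because the cation would bear a bromine.

Step 22
Reactants: 33 [(5aS,6R,7S,9aS)-3-bromo-2,2,5a,7-tetramethyl-7-(triethylsilyloxy)-2,5,5a,6,7,8,9,9a-octahydro-1-benzoxepin-6-yl]methanol
Product: 34 5-({[3-bromo-2,2,5a,7-tetramethyl-7-(triethylsilyloxy)octahydro-1-benzoxepin-6-yl]methyl}sulfanyl)-1-phenyl-1H-tetrazole (10S series)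
Conditions: 1-phenyl-1H-tetrazole-5-thiol, PPh3, DIAD, THF, 0 °C → rt
Reagents that add atoms: 1-phenyl-1H-tetrazole-5-thiol Sc1nnnn1-c1ccccc1
Why: Mitsunobu thioetherification; the acidic thiol displaces the activated primary oxygen at C12 by SN2, which a β-branched primary carbon still allows, and no stereocentre is involved.

Step 23
Reactants: 34 5-({[3-bromo-2,2,5a,7-tetramethyl-7-(triethylsilyloxy)octahydro-1-benzoxepin-6-yl]methyl}sulfanyl)-1-phenyl-1H-tetrazole (10S series)
Product: 35 5-({[3-bromo-2,2,5a,7-tetramethyl-7-(triethylsilyloxy)octahydro-1-benzoxepin-6-yl]methyl}sulfonyl)-1-phenyl-1H-tetrazole (10S series)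
Conditions: H2O2 (30% aq.), (NH4)6Mo7O24·4H2O (cat.), EtOH, 0 °C → rt
Reagents that add atoms: hydrogen peroxide OO
Why: Molybdate-catalysed oxidation of sulfide to sulfone; the electron-poor, hindered vinyl bromide is not epoxidised by the peroxomolybdate.

Step 24
Reactants: 22 (5aS,6S,7R,9aS)-3-bromo-2,2,5a,7-tetramethyl-7-(triethylsilyloxy)-2,5,5a,6,7,8,9,9a-octahydro-1-benzoxepine-6-carbaldehyde; 35 5-({[3-bromo-2,2,5a,7-tetramethyl-7-(triethylsilyloxy)octahydro-1-benzoxepin-6-yl]methyl}sulfonyl)-1-phenyl-1H-tetrazole (10S series)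
Product: 36 C12=C12′ alkene joining the 10R and 10S bromo-oxepine halves (E/Z mixture)
Conditions: 35, KN(SiMe3)2, DME, –78 °C; then 22, –78 °C → rt
Reagents that add atoms: none
Why: Julia–Kocienski olefination: the metalated tetrazolyl sulfone adds to the aldehyde, and Smiles rearrangement with loss of SO2 and tetrazololate gives the alkene; because both ketones are still vinyl bromides, the carbanion meets no enolisable or electrophilic carbonyl other than the aldehyde, and the alkene geometry is of no consequence.

Step 25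
Reactants: 36 C12=C12′ alkene joining the 10R and 10S bromo-oxepine halves
Product: 39 C12=C12′ alkene bis(oxepan-3-one) bis(triethylsilyl ether), via bis(alkenyllithium) 37 (not isolated), via bis(boronate) 38 (not isolated)
Conditions: t-BuLi (4.4 equiv), THF, –78 °C; B(OMe)3, –78 → 0 °C; NaOH (aq), H2O2, 0 °C → rt
Reagents that add atoms: hydrogen peroxide OO
Why: Twofold bromine–lithium exchange, borylation and oxidative 1,2-migration give the two enols, which tautomerise to the C3 ketones; the alkenyllithiums are kept at –78 °C so that β-elimination of the ring oxygen does not compete, and protonation at C4 creates no stereocentre.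

Step 26
Reactants: 39 C12=C12′ alkene bis(oxepan-3-one) bis(triethylsilyl ether)
Product: 40 saturated bis(oxepan-3-one) bis(triethylsilyl ether)
Conditions: H2 (1 atm), Pd/C, EtOAc, rt
Reagents that add atoms: none
Why: Heterogeneous hydrogenation of the only C=C bond; ketones and silyl ethers are inert under these conditions, and both alkene isomers give the same product.

Step 27
Reactants: 40 saturated bis(oxepan-3-one) bis(triethylsilyl ether)
Product: 41 diketo diol (10R,10′S)
Conditions: HF·pyridine, pyridine, THF, 0 °C → rt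
Reagents that add atoms: none
Why: Buffered fluoride cleavage of the two tertiary silyl ethers under non-basic conditions, so that the ketones are not enolised and the tertiary carbinols are not ionised.

Step 28
Reactants: 41 diketo diol (10R,10′S)
Product: 42 CNP0325605.1
Conditions: Ac2O, Sc(OTf)3 (cat.), MeCN, –20 → 0 °C
Reagents that add atoms: acetic anhydride CC(=O)OC(C)=O
Why: Lewis-acid-catalysed acylation, a method suited to hindered tertiary alcohols at low temperature, where elimination of the tertiary carbinols and enol acetate formation at C4 should stay slow; configuration at C10 and C10′ is retained because only the O–H bonds react.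

## Compound list

1 | 3-ethoxycyclohex-2-en-1-one | CCOC1=CC(=O)CCC1 | starting material
2 | rac-3-ethoxy-6-hydroxycyclohex-2-en-1-one | CCOC1=CC(=O)C(O)CC1 | intermediate
3 | 4-ethoxy-2-methylcyclohex-3-ene-1,2-diol (racemic diastereomers, present as dilithium alkoxide) | CCOC1=CC(C)(O)C(O)CC1 | intermediate (not isolated)
4 | rac-4-hydroxy-3-methylcyclohex-2-en-1-one | CC1=CC(=O)CCC1O | intermediate
5 | (S)-4-hydroxy-3-methylcyclohex-2-en-1-one | CC1=CC(=O)CC[C@@H]1O | intermediate
6 | (S)-4-[(tert-butyldimethylsilyl)oxy]-3-methylcyclohex-2-en-1-one | CC1=CC(=O)CC[C@@H]1O[Si](C)(C)C(C)(C)C | intermediate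
7 | [(1-ethoxycyclopropyl)oxy]trimethylsilane | CCOC1(O[Si](C)(C)C)CC1 | starting material
8 | bis(3-ethoxy-3-oxopropyl)zinc | CCOC(=O)CC[Zn]CCC(=O)OCC | intermediate (not isolated)
9 | ethyl 3-[(1S,6S)-6-(tert-butyldimethylsilyloxy)-1-methyl-3-(trimethylsilyloxy)cyclohex-2-en-1-yl]propanoate | CCOC(=O)CC[C@@]1(C)C=C(O[Si](C)(C)C)CC[C@@H]1O[Si](C)(C)C(C)(C)C | intermediate
10 | ethyl 3-[(1S,2R,6S)-6-(tert-butyldimethylsilyloxy)-2-(hydroxymethyl)-1-methyl-3-oxocyclohexyl]propanoate | CCOC(=O)CC[C@@]1(C)[C@H](CO)C(=O)CC[C@@H]1O[Si](C)(C)C(C)(C)C | intermediate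
11 | ethyl 3-[(1S,2R,3R,6S)-6-(tert-butyldimethylsilyloxy)-3-hydroxy-2-(hydroxymethyl)-1,3-dimethylcyclohexyl]propanoate | CCOC(=O)CC[C@@]1(C)[C@H](CO)[C@](C)(O)CC[C@@H]1O[Si](C)(C)C(C)(C)C | intermediate
12 | ethyl 3-[(1S,2R,3R,6S)-3,6-dihydroxy-2-(hydroxymethyl)-1,3-dimethylcyclohexyl]propanoate | CCOC(=O)CC[C@@]1(C)[C@H](CO)[C@](C)(O)CC[C@@H]1O | intermediate (not isolated)
13 | (4aS,5R,6R,8aS)-6-hydroxy-5-(hydroxymethyl)-4a,6-dimethyloctahydro-2H-chromen-2-one | O=C1CC[C@@]2(C)[C@H](CO)[C@](C)(O)CC[C@@H]2O1 | intermediate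
14 | (4aS,5R,6R,8aS)-4a,6-dimethyl-6-(triethylsilyloxy)-5-[(triethylsilyloxy)methyl]octahydro-2H-chromen-2-one | O=C1CC[C@@]2(C)[C@H](CO[Si](CC)(CC)CC)[C@](C)(O[Si](CC)(CC)CC)CC[C@@H]2O1 | intermediate
15 | trimethylaluminium | C[Al](C)C | starting material
16 | diphenyl phosphate of the enol of 14 (ketene acetal phosphate, 10R series) | O=P(Oc1ccccc1)(Oc1ccccc1)OC1=CC[C@@]2(C)[C@H](CO[Si](CC)(CC)CC)[C@](C)(O[Si](CC)(CC)CC)CC[C@@H]2O1 | intermediate (not isolated)
17 | (4aS,5R,6R,8aS)-2,4a,6-trimethyl-6-(triethylsilyloxy)-5-[(triethylsilyloxy)methyl]-4a,5,6,7,8,8a-hexahydro-4H-chromene (key-step precursor, axial-oxygen series) | CC[Si](CC)(CC)O[C@]1(C)CC[C@@H]2OC(C)=CC[C@@]2(C)[C@@H]1CO[Si](CC)(CC)CC | intermediate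
18 | bromoform | BrC(Br)Br | starting material
19 | 7,7-dibromo-2-oxabicyclo[4.1.0]heptane adduct of 17 across C2–C4 (10R series, both cis-fused cyclopropane faces) | CC12O[C@H]3CC[C@@](C)(O[Si](CC)(CC)CC)[C@@H](CO[Si](CC)(CC)CC)[C@]3(C)CC1C2(Br)Br | intermediate (not isolated)
20 | (5aS,6R,7R,9aS)-3-bromo-2-methoxy-2,5a,7-trimethyl-7-(triethylsilyloxy)-6-[(triethylsilyloxy)methyl]-2,5,5a,6,7,8,9,9a-octahydro-1-benzoxepine (C2 epimers; key-step product) | CC[Si](CC)(CC)O[C@]1(C)CC[C@@H]2OC(C)(OC)C(Br)=CC[C@@]2(C)[C@@H]1CO[Si](CC)(CC)CC | intermediate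
21 | (5aS,6R,7R,9aS)-3-bromo-2,2,5a,7-tetramethyl-7-(triethylsilyloxy)-6-[(triethylsilyloxy)methyl]-2,5,5a,6,7,8,9,9a-octahydro-1-benzoxepine | CC[Si](CC)(CC)O[C@]1(C)CC[C@@H]2OC(C)(C)C(Br)=CC[C@@]2(C)[C@@H]1CO[Si](CC)(CC)CC | intermediate
22 | (5aS,6S,7R,9aS)-3-bromo-2,2,5a,7-tetramethyl-7-(triethylsilyloxy)-2,5,5a,6,7,8,9,9a-octahydro-1-benzoxepine-6-carbaldehyde | CC[Si](CC)(CC)O[C@]1(C)CC[C@@H]2OC(C)(C)C(Br)=CC[C@@]2(C)[C@@H]1C=O | intermediate
23 | ethyl 3-[(1S,2R,6S)-6-(tert-butyldimethylsilyloxy)-2-(hydroxymethyl)-1-methyl-3-methylidenecyclohexyl]propanoate | CCOC(=O)CC[C@@]1(C)[C@H](CO)C(=C)CC[C@@H]1O[Si](C)(C)C(C)(C)C | intermediate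
24 | ethyl 3-[(1S,2R,3S,6S)-6-(tert-butyldimethylsilyloxy)-3-hydroxy-2-(hydroxymethyl)-1,3-dimethylcyclohexyl]propanoate | CCOC(=O)CC[C@@]1(C)[C@H](CO)[C@@](C)(O)CC[C@@H]1O[Si](C)(C)C(C)(C)C | intermediate
25 | ethyl 3-[(1S,2R,3S,6S)-3,6-dihydroxy-2-(hydroxymethyl)-1,3-dimethylcyclohexyl]propanoate | CCOC(=O)CC[C@@]1(C)[C@H](CO)[C@@](C)(O)CC[C@@H]1O | intermediate (not isolated)
26 | (4aS,5R,6S,8aS)-6-hydroxy-5-(hydroxymethyl)-4a,6-dimethyloctahydro-2H-chromen-2-one | O=C1CC[C@@]2(C)[C@H](CO)[C@@](C)(O)CC[C@@H]2O1 | intermediate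
27 | (4aS,5R,6S,8aS)-4a,6-dimethyl-6-(triethylsilyloxy)-5-[(triethylsilyloxy)methyl]octahydro-2H-chromen-2-one | O=C1CC[C@@]2(C)[C@H](CO[Si](CC)(CC)CC)[C@@](C)(O[Si](CC)(CC)CC)CC[C@@H]2O1 | intermediate
28 | diphenyl phosphate of the enol of 27 (ketene acetal phosphate, 10S series) | O=P(Oc1ccccc1)(Oc1ccccc1)OC1=CC[C@@]2(C)[C@H](CO[Si](CC)(CC)CC)[C@@](C)(O[Si](CC)(CC)CC)CC[C@@H]2O1 | intermediate (not isolated)
29 | (4aS,5R,6S,8aS)-2,4a,6-trimethyl-6-(triethylsilyloxy)-5-[(triethylsilyloxy)methyl]-4a,5,6,7,8,8a-hexahydro-4H-chromene | CC[Si](CC)(CC)O[C@@]1(C)CC[C@@H]2OC(C)=CC[C@@]2(C)[C@@H]1CO[Si](CC)(CC)CC | intermediate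
30 | 7,7-dibromo-2-oxabicyclo[4.1.0]heptane adduct of 29 across C2–C4 (10S series, both cis-fused cyclopropane faces) | CC12O[C@H]3CC[C@](C)(O[Si](CC)(CC)CC)[C@@H](CO[Si](CC)(CC)CC)[C@]3(C)CC1C2(Br)Br | intermediate (not isolated)
31 | (5aS,6R,7S,9aS)-3-bromo-2-methoxy-2,5a,7-trimethyl-7-(triethylsilyloxy)-6-[(triethylsilyloxy)methyl]-2,5,5a,6,7,8,9,9a-octahydro-1-benzoxepine (C2 epimers) | CC[Si](CC)(CC)O[C@@]1(C)CC[C@@H]2OC(C)(OC)C(Br)=CC[C@@]2(C)[C@@H]1CO[Si](CC)(CC)CC | intermediate
32 | (5aS,6R,7S,9aS)-3-bromo-2,2,5a,7-tetramethyl-7-(triethylsilyloxy)-6-[(triethylsilyloxy)methyl]-2,5,5a,6,7,8,9,9a-octahydro-1-benzoxepine | CC[Si](CC)(CC)O[C@@]1(C)CC[C@@H]2OC(C)(C)C(Br)=CC[C@@]2(C)[C@@H]1CO[Si](CC)(CC)CC | intermediate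
33 | [(5aS,6R,7S,9aS)-3-bromo-2,2,5a,7-tetramethyl-7-(triethylsilyloxy)-2,5,5a,6,7,8,9,9a-octahydro-1-benzoxepin-6-yl]methanol | CC[Si](CC)(CC)O[C@@]1(C)CC[C@@H]2OC(C)(C)C(Br)=CC[C@@]2(C)[C@@H]1CO | intermediate
34 | 1-phenyl-1H-tetrazol-5-yl sulfide of 33 (C12–S, 10S series) | CC[Si](CC)(CC)O[C@@]1(C)CC[C@@H]2OC(C)(C)C(Br)=CC[C@@]2(C)[C@@H]1CSc1nnnn1-c1ccccc1 | intermediate
35 | 1-phenyl-1H-tetrazol-5-yl sulfone (C12–SO2, 10S series) | CC[Si](CC)(CC)O[C@@]1(C)CC[C@@H]2OC(C)(C)C(Br)=CC[C@@]2(C)[C@@H]1CS(=O)(=O)c1nnnn1-c1ccccc1 | intermediate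
36 | C12=C12′ alkene joining the 10R and 10S 3-bromo-2,2-dimethyl-oxepine halves, both C10 oxygens as triethylsilyl ethers (E/Z mixture) | CC[Si](CC)(CC)O[C@]1(C)CC[C@@H]2OC(C)(C)C(Br)=CC[C@@]2(C)[C@@H]1C=C[C@H]1[C@]2(C)CC=C(Br)C(C)(C)O[C@H]2CC[C@]1(C)O[Si](CC)(CC)CC | intermediate
37 | 3,3′-dilithio analogue of 36 | CC[Si](CC)(CC)O[C@]1(C)CC[C@@H]2OC(C)(C)C([Li])=CC[C@@]2(C)[C@@H]1C=C[C@H]1[C@]2(C)CC=C([Li])C(C)(C)O[C@H]2CC[C@]1(C)O[Si](CC)(CC)CC | intermediate (not isolated)
38 | 3,3′-bis(dimethoxyboryl) analogue of 36 | CC[Si](CC)(CC)O[C@]1(C)CC[C@@H]2OC(C)(C)C(B(OC)OC)=CC[C@@]2(C)[C@@H]1C=C[C@H]1[C@]2(C)CC=C(B(OC)OC)C(C)(C)O[C@H]2CC[C@]1(C)O[Si](CC)(CC)CC | intermediate (not isolated)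
39 | C12=C12′ alkene bis(2,2-dimethyloxepan-3-one), C10 and C10′ triethylsilyl ethers | CC[Si](CC)(CC)O[C@]1(C)CC[C@@H]2OC(C)(C)C(=O)CC[C@@]2(C)[C@@H]1C=C[C@H]1[C@]2(C)CCC(=O)C(C)(C)O[C@H]2CC[C@]1(C)O[Si](CC)(CC)CC | intermediate
40 | saturated bis(2,2-dimethyloxepan-3-one), C10 and C10′ triethylsilyl ethers | CC[Si](CC)(CC)O[C@]1(C)CC[C@@H]2OC(C)(C)C(=O)CC[C@@]2(C)[C@@H]1CC[C@H]1[C@]2(C)CCC(=O)C(C)(C)O[C@H]2CC[C@]1(C)O[Si](CC)(CC)CC | intermediate
41 | diketo diol (10R,10′S; didesacetyl target) | O[C@]1(C)CC[C@@H]2OC(C)(C)C(=O)CC[C@@]2(C)[C@@H]1CC[C@H]1[C@]2(C)CCC(=O)C(C)(C)O[C@H]2CC[C@]1(C)O | intermediate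
42 | CNP0325605.1 | CC(=O)O[C@]1(C)CC[C@@H]2OC(C)(C)C(=O)CC[C@@]2(C)[C@@H]1CC[C@H]1[C@]2(C)CCC(=O)C(C)(C)O[C@H]2CC[C@]1(C)OC(C)=O | target

## Step count and least certain steps

Total step count: 28. Longest linear sequence: 21 steps (steps 1–6, 14–23, 24–28); the other branch (steps 1–13, 24–28) has 18.

Step 11, the key step (repeated as step 19).
- What may go wrong: incomplete carbene transfer to a hindered trisubstituted enol ether; premature ionisation of the donor-substituted dibromocyclopropane under the basic conditions; in the silver stage, loss of a proton from the oxocarbenium ion to a dienyl ether instead of capture by methanol; methanolysis of the primary silyl ether. Loss of that silyl ether would not be fatal, since the free C12 alcohol passes steps 12 and 13 and is the substrate of step 22.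
- Fallback, a different ring enlargement that starts from 17 and rejoins at 21: dimethyldioxirane epoxidation of 17 and opening with methanol give the 2-methoxy-2-methyl-tetrahydropyran-3-ol F1. Me3Al replaces methoxy by methyl to give the 2,2-dimethyl-tetrahydropyran-3-ol F2. Dess–Martin oxidation gives the 2,2-dimethyl-tetrahydropyran-3-one F3. Tiffeneau–Demjanov-type enlargement with Me3SiCHN2 and Me3Al inserts CH2 on the unsubstituted side of the carbonyl to give the 2,2-dimethyl-oxepan-3-one F4. (PhO)3P, Br2 and Et3N convert F4, which can enolise only towards C4, into the vinyl bromide 21.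
- For step 19 the same sequence starts from 29, passes the methoxy alcohol F5, the dimethyl alcohol F6, the tetrahydropyranone F7 and the oxepanone F8, and rejoins at 32.

Step 6.
- What may go wrong: poor facial selectivity at C11, because both faces of the enol ether are flanked by the quaternary C6, or protodesilylation without C–C bond formation.
- Fallback, from 9 back to 10, with the C11 hydrogen introduced last instead of C12: dimethyl(methylidene)ammonium iodide gives the Mannich base F9. MeI and then NaHCO3 eliminate it to the α-methylene ketone F10. Copper-catalysed conjugate borylation (B2pin2, CuCl, NaOtBu, bisphosphine, MeOH) gives the β-boryl ketone F11 by protonation of the C11-substituted enolate. NaBO3 oxidation of the C–B bond returns to 10. A proton that enters on the face the carbon electrophile preferred gives the opposite C11 configuration, so this route is complementary to step 6.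

Step 15.
- What may go wrong: poor facial selectivity in the capture of the C10 radical, since equatorial capture builds a 1,3-diaxial methyl/methyl interaction, or simple reduction of the alkene.
- Fallback, from 23 back to 24 under reagent-approach control: mCPBA with NaHCO3 epoxidises the exocyclic alkene from the equatorial face, away from the axial C6 methyl, to give the spiro-epoxide F12. PhSNa opens it at the methylene carbon to the hydroxy sulfide F13. Raney Ni removes sulfur and gives 24.

Step 24.
- What may go wrong: slow addition of a β-branched sulfonyl carbanion to an aldehyde flanked by two fully substituted carbons, so that self-condensation of the sulfone or enolisation and epimerisation of the aldehyde at C11 take over.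
- Fallback, from 21 and 33 back to 36, making the C12–C12′ bond intramolecularly by Ramberg–Bäcklund reaction: PPTS in MeOH frees the primary alcohol F14 from 21, and I2, PPh3 and imidazole give the iodide F15. Mitsunobu reaction of 33 with thioacetic acid gives the thioacetate F16. K2CO3 in MeOH releases the thiolate, which is alkylated by F15 to the sulfide F17. Molybdate-catalysed H2O2 oxidation gives the sulfone F18. KOH on Al2O3 with CBr2F2 effects α-halogenation, episulfone formation and loss of SO2 to give 36.

Step 25.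
- What may go wrong: incomplete twofold exchange, protonation of one alkenyllithium before borylation (leaving a C3–H alkene), or β-elimination of the ring oxygen from the alkenyllithium with opening of the oxepine.
- Fallback, from 36 back to 39 without organolithiums: Miyaura borylation (B2pin2, PdCl2(dppf), KOAc, dioxane, 80 °C) gives the bis(pinacol boronate) F19, and NaBO3 in aqueous THF oxidises both C–B bonds to give 39.

## Further compounds

F1 | step 11 | 2-methoxy-2-methyl-tetrahydropyran-3-ol from 17 (10R series, C2 and C3 epimers) | CC[Si](CC)(CC)O[C@]1(C)CC[C@@H]2OC(C)(OC)C(O)C[C@@]2(C)[C@@H]1CO[Si](CC)(CC)CC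
F2 | step 11 | 2,2-dimethyl-tetrahydropyran-3-ol (10R series) | CC[Si](CC)(CC)O[C@]1(C)CC[C@@H]2OC(C)(C)C(O)C[C@@]2(C)[C@@H]1CO[Si](CC)(CC)CC
F3 | step 11 | 2,2-dimethyl-tetrahydropyran-3-one (10R series) | CC[Si](CC)(CC)O[C@]1(C)CC[C@@H]2OC(C)(C)C(=O)C[C@@]2(C)[C@@H]1CO[Si](CC)(CC)CC
F4 | step 11 | 2,2-dimethyl-oxepan-3-one (10R series) | CC[Si](CC)(CC)O[C@]1(C)CC[C@@H]2OC(C)(C)C(=O)CC[C@@]2(C)[C@@H]1CO[Si](CC)(CC)CC
F5 | step 19 | 2-methoxy-2-methyl-tetrahydropyran-3-ol from 29 (10S series, C2 and C3 epimers) | CC[Si](CC)(CC)O[C@@]1(C)CC[C@@H]2OC(C)(OC)C(O)C[C@@]2(C)[C@@H]1CO[Si](CC)(CC)CC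
F6 | step 19 | 2,2-dimethyl-tetrahydropyran-3-ol (10S series) | CC[Si](CC)(CC)O[C@@]1(C)CC[C@@H]2OC(C)(C)C(O)C[C@@]2(C)[C@@H]1CO[Si](CC)(CC)CC
F7 | step 19 | 2,2-dimethyl-tetrahydropyran-3-one (10S series) | CC[Si](CC)(CC)O[C@@]1(C)CC[C@@H]2OC(C)(C)C(=O)C[C@@]2(C)[C@@H]1CO[Si](CC)(CC)CC
F8 | step 19 | 2,2-dimethyl-oxepan-3-one (10S series) | CC[Si](CC)(CC)O[C@@]1(C)CC[C@@H]2OC(C)(C)C(=O)CC[C@@]2(C)[C@@H]1CO[Si](CC)(CC)CC
F9 | step 6 | Mannich base, 2-[(dimethylamino)methyl] ketone (C11 epimers) | CCOC(=O)CC[C@@]1(C)C(CN(C)C)C(=O)CC[C@@H]1O[Si](C)(C)C(C)(C)C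
F10 | step 6 | α-methylene ketone | CCOC(=O)CC[C@@]1(C)C(=C)C(=O)CC[C@@H]1O[Si](C)(C)C(C)(C)C
F11 | step 6 | β-(pinacolboryl) ketone | CCOC(=O)CC[C@@]1(C)[C@H](CB2OC(C)(C)C(C)(C)O2)C(=O)CC[C@@H]1O[Si](C)(C)C(C)(C)C
F12 | step 15 | spiro-epoxide at C10 (oxygen equatorial) | CCOC(=O)CC[C@@]1(C)[C@H](CO)[C@]2(CO2)CC[C@@H]1O[Si](C)(C)C(C)(C)C
F13 | step 15 | C10 carbinol bearing a (phenylsulfanyl)methyl group | CCOC(=O)CC[C@@]1(C)[C@H](CO)[C@@](CSc2ccccc2)(O)CC[C@@H]1O[Si](C)(C)C(C)(C)C
F14 | step 24 | C12 primary alcohol of the 10R series | CC[Si](CC)(CC)O[C@]1(C)CC[C@@H]2OC(C)(C)C(Br)=CC[C@@]2(C)[C@@H]1CO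
F15 | step 24 | C12 iodide of the 10R series | CC[Si](CC)(CC)O[C@]1(C)CC[C@@H]2OC(C)(C)C(Br)=CC[C@@]2(C)[C@@H]1CI
F16 | step 24 | C12 thioacetate of the 10S series | CC[Si](CC)(CC)O[C@@]1(C)CC[C@@H]2OC(C)(C)C(Br)=CC[C@@]2(C)[C@@H]1CSC(C)=O
F17 | step 24 | C12–S–C12′ sulfide | CC[Si](CC)(CC)O[C@]1(C)CC[C@@H]2OC(C)(C)C(Br)=CC[C@@]2(C)[C@@H]1CSC[C@H]1[C@]2(C)CC=C(Br)C(C)(C)O[C@H]2CC[C@]1(C)O[Si](CC)(CC)CC
F18 | step 24 | C12–SO2–C12′ sulfone | CC[Si](CC)(CC)O[C@]1(C)CC[C@@H]2OC(C)(C)C(Br)=CC[C@@]2(C)[C@@H]1CS(=O)(=O)C[C@H]1[C@]2(C)CC=C(Br)C(C)(C)O[C@H]2CC[C@]1(C)O[Si](CC)(CC)CC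
F19 | step 25 | 3,3′-bis(pinacol boronate) of 36 | CC[Si](CC)(CC)O[C@]1(C)CC[C@@H]2OC(C)(C)C(B3OC(C)(C)C(C)(C)O3)=CC[C@@]2(C)[C@@H]1C=C[C@H]1[C@]2(C)CC=C(B3OC(C)(C)C(C)(C)O3)C(C)(C)O[C@H]2CC[C@]1(C)O[Si](CC)(CC)CC
A1 | alternative 1 | C2-symmetric bis(cyclohexenecarbaldehyde) | O=C[C@]1(C)[C@@H](O[Si](C)(C)C(C)(C)C)C=C[C@@H](O[Si](C)(C)C(C)(C)C)[C@H]1CC[C@@H]1[C@H](O[Si](C)(C)C(C)(C)C)C=C[C@H](O[Si](C)(C)C(C)(C)C)[C@@]1(C)C=O
A2 | alternative 1 | (2E,6E)-2,7-dimethylocta-2,6-dienedial | O=C/C(C)=C/CC/C=C(\C)C=O
A3 | alternative 1 | (1E,3E)-1,4-bis(tert-butyldimethylsilyloxy)buta-1,3-diene | CC(C)(C)[Si](C)(C)O/C=C/C=C/O[Si](C)(C)C(C)(C)C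
A4 | alternative 2 | C2-symmetric tetracyclic bis(exocyclic methylene) diol | C=C1CC[C@@H]2OC(C)(C)[C@@H](O)CC[C@@]2(C)[C@@H]1CC[C@H]1[C@]2(C)CC[C@H](O)C(C)(C)O[C@H]2CCC1=C
A5 | alternative 2 | tetraepoxide bis(allylsilane), C9 and C12 trans across each C10=C11 bond | CC1(C)O[C@H]1CC[C@]1(C)O[C@H]1CC/C(C[Si](C)(C)C)=C/CC/C=C(/CC[C@@H]1O[C@@]1(C)CC[C@@H]1OC1(C)C)C[Si](C)(C)C
A6 | alternative 3 | bicyclo[4.1.0]heptanol with the cyclopropane cis to the hydroxyl | O[C@H]1CC[C@@H](OCc2ccc(OC)cc2)[C@H]2C[C@@]12CCC=C(C)C
A7 | alternative 3 | 2-(4-methylpent-3-enyl)cyclohex-2-enol with a 4-methoxybenzyl ether at C10 | O[C@H]1CC[C@@H](OCc2ccc(OC)cc2)C=C1CCC=C(C)C
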